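Per cent of the left-handed and right-handed substrate charged together is the unit of the readings below, so I divide a reading by 0.5 to get the fraction of that substrate's own charge left.

common to all: left-handed substrate 0.28 M; right-handed substrate 0.28 M
- Friday's: partner 0.84 M; protic impurity 0.056 M; free catalyst 31 mM; run made earlier
- Tuesday's: partner 0.84 M; protic impurity 0.056 M; free catalyst 48 mM; run made earlier
- Wednesday's: partner 1.3 M; protic impurity 0.056 M; free catalyst 22 mM; run made earlier
- flask: partner 0.840 M; protic impurity 0.0560 M; free catalyst 22 mM; time 2.0 h

- Friday's (time / min: left-handed substrate / %, right-handed substrate / %): 8.00: 41.0, 48.1; 12.0: 38.7, 47.3; 20.0: 36.3, 47.4; 40.0: 31.2, 45.6; 60.0: 27.2, 44.5; 90.0: 23.8, 44.1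
- Tuesday's (time / min: left-handed substrate / %, right-handed substrate / %): 8.00: 37.7, 46.8; 12.0: 35.3, 46.8; 20.0: 30.9, 44.5; 40.0: 24.2, 43.4; 60.0: 18.9, 41.9; 90.0: 14.7, 39.8
- Wednesday's (time / min: left-handed substrate / %, right-handed substrate / %): 8.00: 42.9, 47.8; 25.0: 36.0, 47.3; 40.0: 31.8, 46.4; 60.0: 28.2, 45.8; 90.0: 24.5, 46.2

(readings scatter by 0.5 percentage points)

1. part of the left-handed substrate and right-handed substrate charged together that has reacted at 2.0 h
2. excess of left-handed product over right-handed product in the product at 2.0 h
3. excess of right-handed substrate over left-handed substrate among what is left of the two at 2.0 h

- free catalyst is single-handed; left-handed substrate and right-handed substrate are mirror images of each other, charged as a racemate, each of them at the stated concentration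
- on the list of suspects stand: free catalyst + left-handed substrate <-> catalyst intermediate A; free catalyst + right-handed substrate <-> catalyst intermediate B; 2 partner -> homo dimer; partner + catalyst intermediate B -> free catalyst + right-handed product; partner + protic impurity -> quenched reagent; partner + catalyst intermediate A -> free catalyst + left-handed product
- an excess is the difference of the two amounts in percent of their sum
- an excess is below zero if the other one leads

1. I carry one quantity, s = 5.37: the logarithm of the fraction of left-handed substrate left over the logarithm of the fraction of right-handed substrate left, the selectivity factor. I read it at 90.0 min of Tuesday's run, whose left-handed reading is the lowest.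
2. The flask has Wednesday's catalyst charge. Its c(partner) × time is more than Wednesday's at 60.0 min and less than Wednesday's at 90.0 min, so I take the mean of those readings: left-handed substrate 26.3%, a fraction left of 52.7%.
3. Then s gives a right-handed fraction left of 88.7%, or 44.4%. So I expect c 29.3% and eS 25.6%. For eP I get 61.8%, counting substrate held on catalyst as product.
4. Keep it stirring until 2.0 h: at fixed s, the excess of right-handed substrate grows as the fraction left falls.
5. The forecast differs from my c and eP: c 26.5% (22.5% to 30%), eP 68% (58% to 77%), eS 25% (21% to 29%). Its ground: “The rate slows with time as partner is lost to impurity, dimerisation and reaction.”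

The flask gives c 27.6%, eP 70.8% and eS 25.3%.

    free catalyst + left-handed substrate ⇌ catalyst intermediate A (K = 16.0 /M, k = 99.6 /M/min)
    free catalyst + right-handed substrate ⇌ catalyst intermediate B (K = 5.01 /M, k = 103 /M/min)
    2 partner → homo dimer (k = 0.0167 /M/min)
    partner + catalyst intermediate B → free catalyst + right-handed product (k = 0.101 /M/min)
    partner + protic impurity → quenched reagent (k = 0.191 /M/min)
    partner + catalyst intermediate A → free catalyst + left-handed product (k = 0.244 /M/min)

In the flask, protic impurity falls to 20.7% of its charge by 0.200 h while partner falls to 68.2%, and catalyst intermediate A already holds 61.4% of the catalyst. Left-handed product, in per cent of both substrates charged, then climbs from 4.91% to 20.9% at 2.00 h, as partner sinks to 17% of its charge, and s turns the 54% of its own charge of left-handed substrate left into 89.2% of right-handed substrate's own charge left, against 91%. In the neighbour with 0.088 M of free catalyst, s turns 7.2% of the left-handed substrate's own charge left into 61.3% of the right-handed substrate's own charge left, against 58%.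

(The data stem from a simulated flask with constants of no real substance; noise was put on by code.)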